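**Retrosynthetic overview**

1. The strategy rests on ring C (O1, C2, C3, C4, C4a, C8a). O1–C8a–C4a–C4 is read as the heterodiene of an ortho-quinone methide from a hexasubstituted salicylaldehyde, and C2–C3 as the vinyl group of 4-vinylphenol (ring B). One (4+2) union forms O1–C2 and C3–C4 and sets C2.
2. The C4 ketone comes afterwards from the C4 methyl ether by DDQ oxidation, followed by one acidic global deprotection.
3. The salicylaldehyde comes from a symmetric 4-alkyl-3,5-bis(MOM)phenol by ortho C-prenylation (future C8) and magnesium-mediated ortho-formylation (future C4); the symmetry fixes the regiochemistry.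
4. The C6 side chain is grown from a prenyl group placed by lithiation between the two MOM ethers: Shi epoxidation sets the (R) centre, and an aluminium amide isomerisation gives the isopropenyl carbinol.
5. Ring A is bought as phloroglucinol and ring B as 4-acetoxystyrene; ring C is the only ring formed (step 11).

Key step: step 11

Remark: the (R) enantiomer of the phosphoric acid is assumed to deliver 2S; the sense of induction of this new reaction is not predictable with certainty, and the (S) acid is used in the same way if it proves opposite.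
Remark: compound 19 is drawn 2,4-cis; its C4 epimer would be carried on equally, since C4 becomes the carbonyl carbon in step 13.

**Route**

Step 1
Reactants: 1 phloroglucinol
Product: 2 3,5-bis(methoxymethoxy)phenol
Conditions: MOMCl (2.0 equiv), iPr2NEt, DMF, 0 °C to rt; chromatography
Reagents that add atoms: chloromethyl methyl ether, COCCl
Why: Williamson-type O-alkylation with a limiting amount of MOMCl should give the bis-ether statistically beside mono- and tris-ethers, from which it is separated; the three hydroxyls are equivalent, so only one bis-ether exists.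

Step 2
Reactants: 2 3,5-bis(methoxymethoxy)phenol
Product: 3 [3,5-bis(methoxymethoxy)phenoxy]triisopropylsilane
Conditions: TIPSCl, imidazole, DMF, rt
Reagents that add atoms: triisopropylsilyl chloride, CC(C)[Si](Cl)(C(C)C)C(C)C
Why: Silylation of the remaining phenol gives an ether that survives n-BuLi and the basic epoxidation medium and does not direct lithiation.

Step 3
Reactants: 3 [3,5-bis(methoxymethoxy)phenoxy]triisopropylsilane; 4 prenyl bromide
Product: 6 [3,5-bis(methoxymethoxy)-4-(3-methylbut-2-enyl)phenoxy]triisopropylsilane, via aryllithium 5 (not isolated)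
Conditions: n-BuLi, THF, 0 °C; then CuI (10 mol %), prenyl bromide, −40 °C to rt
Reagents that add atoms: none
Why: Directed ortho-metalation places lithium at the carbon flanked by both MOM ethers (double chelation), and copper-catalysed allylation of the aryllithium with the primary bromide should give the linear prenyl arene.

Step 4
Reactants: 6 [3,5-bis(methoxymethoxy)-4-(3-methylbut-2-enyl)phenoxy]triisopropylsilane
Product: 7 [4-{[(2R)-3,3-dimethyloxiran-2-yl]methyl}-3,5-bis(methoxymethoxy)phenoxy]triisopropylsilane
Conditions: D-fructose-derived Shi ketone (30 mol %), KHSO5 (as Oxone, 2KHSO5·KHSO4·K2SO4), K2CO3, Bu4NHSO4, MeCN/CH2(OMe)2/aq. Na2B4O7–Na2EDTA buffer, 0 °C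
Reagents that add atoms: potassium peroxymonosulfate, [K+].[O-]S(=O)(=O)OO
Why: Shi asymmetric epoxidation, in which the chiral dioxirane attacks the trisubstituted prenyl alkene through the spiro transition state that leads to the (R) epoxide; this sets the later carbinol centre, and the buffered basic medium spares the MOM and silyl ethers.

Step 5
Reactants: 7 [4-{[(2R)-3,3-dimethyloxiran-2-yl]methyl}-3,5-bis(methoxymethoxy)phenoxy]triisopropylsilane
Product: 8 (2R)-1-[2,6-bis(methoxymethoxy)-4-(triisopropylsilyloxy)phenyl]-3-methylbut-3-en-2-ol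
Conditions: Et2AlCl, lithium 2,2,6,6-tetramethylpiperidide, toluene, 0 °C; aq. potassium sodium tartrate (KNaC4H4O6) work-up
Reagents that add atoms: none
Why: Yamamoto-type aluminium amide isomerisation of a trisubstituted epoxide, in which aluminium weakens the tertiary C–O bond and the amide removes a methyl proton syn to oxygen; the isopropenyl carbinol forms with the C–O bond of the stereocentre untouched, so (R) is retained.

Step 6
Reactants: 8 (2R)-1-[2,6-bis(methoxymethoxy)-4-(triisopropylsilyloxy)phenyl]-3-methylbut-3-en-2-ol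
Product: 9 tert-butyl{[(2R)-1-[2,6-bis(methoxymethoxy)-4-(triisopropylsilyloxy)phenyl]-3-methylbut-3-en-2-yl]oxy}dimethylsilane
Conditions: TBSCl, imidazole, DMAP (cat.), DMF, rt
Reagents that add atoms: tert-butyldimethylsilyl chloride, CC(C)(C)[Si](C)(C)Cl
Why: Standard silylation of the secondary allylic alcohol keeps the hydroxyl out of the later alkylation, orthoformate and oxidation chemistry.

Step 7
Reactants: 9 tert-butyl{[(2R)-1-[2,6-bis(methoxymethoxy)-4-(triisopropylsilyloxy)phenyl]-3-methylbut-3-en-2-yl]oxy}dimethylsilane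
Product: 10 4-[(2R)-2-(tert-butyldimethylsilyloxy)-3-methylbut-3-enyl]-3,5-bis(methoxymethoxy)phenol
Conditions: Bu4NF (1.1 equiv), AcOH (1.1 equiv), THF, 0 °C
Reagents that add atoms: none
Why: Fluoride cleaves the aryl silyl ether (phenoxide leaving group) much faster than the hindered secondary alkyl TBS ether, and acetic acid buffers the phenoxide.

Step 8
Reactants: 10 4-[(2R)-2-(tert-butyldimethylsilyloxy)-3-methylbut-3-enyl]-3,5-bis(methoxymethoxy)phenol; 4 prenyl bromide
Product: 12 4-[(2R)-2-(tert-butyldimethylsilyloxy)-3-methylbut-3-enyl]-3,5-bis(methoxymethoxy)-2-(3-methylbut-2-enyl)phenol, via sodium phenoxide 11 (not isolated)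
Conditions: NaH (1.05 equiv), toluene, 0 °C; then prenyl bromide (1.1 equiv), rt
Reagents that add atoms: none
Why: Classical phenoxide C-allylation, in which the tight sodium ion pair in a non-polar solvent is alkylated at carbon ortho to oxygen; para is blocked and the two ortho positions are equivalent by symmetry, so a single constitution should result.

Step 9
Reactants: 12 4-[(2R)-2-(tert-butyldimethylsilyloxy)-3-methylbut-3-enyl]-3,5-bis(methoxymethoxy)-2-(3-methylbut-2-enyl)phenol
Product: 14 2-hydroxy-4,6-bis(methoxymethoxy)-3-(3-methylbut-2-enyl)-5-[(2R)-2-(tert-butyldimethylsilyloxy)-3-methylbut-3-enyl]benzaldehyde, via hydroxymethyl phenol 13 (not isolated)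
Conditions: MgCl2, Et3N, (CH2O)n, MeCN, reflux
Reagents that add atoms: formaldehyde (from paraformaldehyde), C=O
Why: Casnati–Skattebøl ortho-formylation, in which the magnesium phenoxide delivers formaldehyde to the only free ring position, ortho to the hydroxyl, and a second formaldehyde oxidises the hydroxymethyl intermediate by hydride transfer; MgCl2 and Et3N only mediate.

Step 10
Reactants: 15 4-acetoxystyrene
Product: 16 4-vinylphenol
Conditions: K2CO3 (cat.), MeOH, 0 °C; aq. NH4Cl; used at once
Reagents that add atoms: none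
Why: Base-catalysed transesterification of the aryl acetate with methanol frees the phenol, which is used immediately because it polymerises on storage.

Step 11
Reactants: 14 2-hydroxy-4,6-bis(methoxymethoxy)-3-(3-methylbut-2-enyl)-5-[(2R)-2-(tert-butyldimethylsilyloxy)-3-methylbut-3-enyl]benzaldehyde; 16 4-vinylphenol
Product: 19 (2S,4S)-2-(4-hydroxyphenyl)-4-methoxy-5,7-bis(methoxymethoxy)-8-(3-methylbut-2-enyl)-6-[(2R)-2-(tert-butyldimethylsilyloxy)-3-methylbut-3-enyl]chroman, via dimethyl acetal 17 (not isolated), via methoxy ortho-quinone methide 18 (not isolated)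
Conditions: HC(OMe)3 (2 equiv), (R)-TRIP [(R)-3,3′-bis(2,4,6-triisopropylphenyl)-1,1′-binaphthyl-2,2′-diyl hydrogen phosphate, 10 mol %], 5 Å MS, toluene, −20 to 0 °C
Reagents that add atoms: trimethyl orthoformate, COC(OC)OC
Why: Proposed new method: the acid should convert aldehyde 14 with HC(OMe)3 into acetal 17, whose ionisation with loss of methanol gives the hydrogen-bonded methoxy ortho-quinone methide 18 (equivalently the aryl(methoxy)carbenium phosphate), while the phosphoryl oxygen holds the phenolic hydroxyl of 16 so that its terminal vinyl carbon attacks C4 and the benzylic carbon is captured by the ring-A oxygen. The closest known reactions are the chiral phosphoric acid catalysed (4+2) cycloadditions of ortho-quinone methides with hydroxystyrenes and the achiral acid-mediated union of salicylaldehydes, orthoformates and styrenes to 4-alkoxy-2-arylchromans; their combination on a vinylphenol with a para hydroxyl is what is new. Ring C closes either in a concerted inverse-electron-demand hetero-Diels–Alder reaction or, more probably, stepwise by C3–C4 bond formation followed by a 6-exo-trig oxa-1,6-addition of the C8a hydroxyl to the para-quinone methide derived from 16, the bifunctional mode known for phosphoric acid catalysed additions to para-quinone methides. C2 is set by the chiral phosphate, which is bound to both partners when the C–O bond forms, whereas C4 follows from the substrate (aryl and methoxy both pseudo-equatorial, hence 2,4-cis) and is erased in step 13. The step needs regioselectivity, which the polarity of the partners fixes (nucleophilic CH2 terminus to electrophilic C4, aryl on C2), site selectivity, which the single free hydroxyl next to the prenyl carbon secures (the other ring-A oxygens are MOM ethers, so prenyl ends on C8 and the chain on C6), and chemoselectivity over the prenyl and isopropenyl alkenes, which are far less nucleophilic than the hydroxystyrene and cannot reach C4 intramolecularly. The weak acid and low temperature should spare the MOM acetals, the silyl ether and the prenyl group and keep the O1–C2 bond from reopening.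

Step 12
Reactants: 19 (2S,4S)-2-(4-hydroxyphenyl)-4-methoxy-5,7-bis(methoxymethoxy)-8-(3-methylbut-2-enyl)-6-[(2R)-2-(tert-butyldimethylsilyloxy)-3-methylbut-3-enyl]chroman
Product: 20 4-{(2S,4S)-4-methoxy-5,7-bis(methoxymethoxy)-8-(3-methylbut-2-enyl)-6-[(2R)-2-(tert-butyldimethylsilyloxy)-3-methylbut-3-enyl]chroman-2-yl}phenyl acetate
Conditions: Ac2O, pyridine, DMAP (cat.), CH2Cl2, 0 °C
Reagents that add atoms: acetic anhydride, CC(=O)OC(C)=O
Why: Acylation of the only free hydroxyl masks the ring-B phenol so that DDQ cannot oxidise it toward a para-quinone methide in the next step.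

Step 13
Reactants: 20 4-{(2S,4S)-4-methoxy-5,7-bis(methoxymethoxy)-8-(3-methylbut-2-enyl)-6-[(2R)-2-(tert-butyldimethylsilyloxy)-3-methylbut-3-enyl]chroman-2-yl}phenyl acetate
Product: 22 4-{(2S)-5,7-bis(methoxymethoxy)-8-(3-methylbut-2-enyl)-4-oxo-6-[(2R)-2-(tert-butyldimethylsilyloxy)-3-methylbut-3-enyl]chroman-2-yl}phenyl acetate, via C4 hemiketal 21 (not isolated)
Conditions: DDQ (1.3 equiv), CH2Cl2/pH 7 phosphate buffer (10:1), 0 °C to rt
Reagents that add atoms: water, O
Why: DDQ oxidative cleavage of an electron-rich benzylic ether, in which hydride is abstracted from C4, the position stabilised by both the methoxy group and the trioxygenated ring A, and water converts the oxocarbenium ion through the hemiketal into the ketone; C2 is not touched.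

Step 14
Reactants: 22 4-{(2S)-5,7-bis(methoxymethoxy)-8-(3-methylbut-2-enyl)-4-oxo-6-[(2R)-2-(tert-butyldimethylsilyloxy)-3-methylbut-3-enyl]chroman-2-yl}phenyl acetate
Product: 23 (2S)-5,7-dihydroxy-2-(4-hydroxyphenyl)-6-[(2R)-2-hydroxy-3-methylbut-3-enyl]-8-(3-methylbut-2-enyl)chroman-4-one
Conditions: HCl (ca. 1.5 M in MeOH), THF, rt to 40 °C
Reagents that add atoms: none
Why: Acid-catalysed methanolysis (acetal exchange, desilylation, transesterification) should remove both MOM groups, the TBS ether and the acetate in one operation under non-basic conditions, so the flavanone does not open to the chalcone and C2 is kept.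

**Compound list**

1 | phloroglucinol | Oc1cc(O)cc(O)c1 | starting material
2 | 3,5-bis(methoxymethoxy)phenol | COCOc1cc(O)cc(OCOC)c1 | intermediate
3 | [3,5-bis(methoxymethoxy)phenoxy]triisopropylsilane | COCOc1cc(OCOC)cc(O[Si](C(C)C)(C(C)C)C(C)C)c1 | intermediate
4 | prenyl bromide | CC(C)=CCBr | starting material
5 | 2,6-bis(methoxymethoxy)-4-(triisopropylsilyloxy)phenyllithium | [Li]c1c(OCOC)cc(O[Si](C(C)C)(C(C)C)C(C)C)cc1OCOC | intermediate (not isolated)
6 | [3,5-bis(methoxymethoxy)-4-(3-methylbut-2-enyl)phenoxy]triisopropylsilane | CC(C)=CCc1c(OCOC)cc(O[Si](C(C)C)(C(C)C)C(C)C)cc1OCOC | intermediate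
7 | [4-{[(2R)-3,3-dimethyloxiran-2-yl]methyl}-3,5-bis(methoxymethoxy)phenoxy]triisopropylsilane | CC1(C)O[C@@H]1Cc1c(OCOC)cc(O[Si](C(C)C)(C(C)C)C(C)C)cc1OCOC | intermediate
8 | (2R)-1-[2,6-bis(methoxymethoxy)-4-(triisopropylsilyloxy)phenyl]-3-methylbut-3-en-2-ol | C=C(C)[C@H](O)Cc1c(OCOC)cc(O[Si](C(C)C)(C(C)C)C(C)C)cc1OCOC | intermediate
9 | TBS ether of 8 | C=C(C)[C@H](O[Si](C)(C)C(C)(C)C)Cc1c(OCOC)cc(O[Si](C(C)C)(C(C)C)C(C)C)cc1OCOC | intermediate
10 | 4-[(2R)-2-(tert-butyldimethylsilyloxy)-3-methylbut-3-enyl]-3,5-bis(methoxymethoxy)phenol | C=C(C)[C@H](O[Si](C)(C)C(C)(C)C)Cc1c(OCOC)cc(O)cc1OCOC | intermediate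
11 | sodium phenoxide of 10 | C=C(C)[C@H](O[Si](C)(C)C(C)(C)C)Cc1c(OCOC)cc([O-])cc1OCOC.[Na+] | intermediate (not isolated)
12 | 2-prenyl derivative of phenol 10 | C=C(C)[C@H](O[Si](C)(C)C(C)(C)C)Cc1c(OCOC)c(CC=C(C)C)c(O)cc1OCOC | intermediate
13 | 6-(hydroxymethyl) derivative of phenol 12 | C=C(C)[C@H](O[Si](C)(C)C(C)(C)C)Cc1c(OCOC)c(CC=C(C)C)c(O)c(CO)c1OCOC | intermediate (not isolated)
14 | 2-hydroxy-4,6-bis(methoxymethoxy)-3-prenyl-5-[(2R)-2-(tert-butyldimethylsilyloxy)-3-methylbut-3-enyl]benzaldehyde | C=C(C)[C@H](O[Si](C)(C)C(C)(C)C)Cc1c(OCOC)c(CC=C(C)C)c(O)c(C=O)c1OCOC | intermediate (key-step precursor)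
15 | 4-acetoxystyrene | CC(=O)Oc1ccc(C=C)cc1 | starting material
16 | 4-vinylphenol | C=Cc1ccc(O)cc1 | intermediate
17 | dimethyl acetal of aldehyde 14 | C=C(C)[C@H](O[Si](C)(C)C(C)(C)C)Cc1c(OCOC)c(CC=C(C)C)c(O)c(C(OC)OC)c1OCOC | intermediate (not isolated)
18 | methoxy ortho-quinone methide from 17 (drawn E) | C=C(C)[C@H](O[Si](C)(C)C(C)(C)C)CC1=C(OCOC)/C(=C\OC)C(=O)C(CC=C(C)C)=C1OCOC | intermediate (not isolated)
19 | (2S,4S)-4-methoxyflavan with free ring-B phenol | C=C(C)[C@H](O[Si](C)(C)C(C)(C)C)Cc1c(OCOC)c(CC=C(C)C)c2c(c1OCOC)[C@@H](OC)C[C@@H](c1ccc(O)cc1)O2 | intermediate (key-step product)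
20 | ring-B acetate of 19 | C=C(C)[C@H](O[Si](C)(C)C(C)(C)C)Cc1c(OCOC)c(CC=C(C)C)c2c(c1OCOC)[C@@H](OC)C[C@@H](c1ccc(OC(C)=O)cc1)O2 | intermediate
21 | C4 hemiketal of 22 (both C4 epimers) | C=C(C)[C@H](O[Si](C)(C)C(C)(C)C)Cc1c(OCOC)c(CC=C(C)C)c2c(c1OCOC)C(O)(OC)C[C@@H](c1ccc(OC(C)=O)cc1)O2 | intermediate (not isolated)
22 | protected (2S)-flavanone | C=C(C)[C@H](O[Si](C)(C)C(C)(C)C)Cc1c(OCOC)c(CC=C(C)C)c2c(c1OCOC)C(=O)C[C@@H](c1ccc(OC(C)=O)cc1)O2 | intermediate
23 | (2S)-5,7-dihydroxy-2-(4-hydroxyphenyl)-6-[(2R)-2-hydroxy-3-methylbut-3-enyl]-8-(3-methylbut-2-enyl)chroman-4-one | C=C(C)[C@H](O)Cc1c(O)c(CC=C(C)C)c2c(c1O)C(=O)C[C@@H](c1ccc(O)cc1)O2 | target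

**Step count**

Total: 14 steps. Longest linear sequence: 13 steps (steps 1–9 and 11–14 from phloroglucinol); step 10 is a one-step side branch.

**Steps most likely to fail**

Step 11 (proposed new method). The stabilised methoxy carbenium ion may react too slowly, so that the vinylphenol oligomerises under acid first. Facial control may be poor because the phenolic hydroxyl that anchors the catalyst is remote from the reacting alkene. Reversible opening of the O1–C2 bond may erode the configuration at C2.
Fallback by known chemistry, setting out from 14 and returning at 22: MeMgBr (3 equiv, THF, 0 °C) should add to the aldehyde to give the secondary benzylic alcohol F1. MnO2 in CH2Cl2 should oxidise it to the 2-hydroxyacetophenone F2. Heating with Me2NCH(OMe)2 in toluene should give the enaminone F3, and PPTS in warm toluene should close it with loss of dimethylamine to the chromone F4. A rhodium-catalysed asymmetric 1,4-addition of 4-acetoxyphenylboronic acid ([Rh(OH)(cod)]2 with an electron-poor atropisomeric bisphosphine of the MeO-BIPHEP family, the enantiomer that delivers 2S, CH2Cl2/H2O, rt, no added base) should then give flavanone 22 directly.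

Step 13. Hydride may be abstracted from the doubly activated benzylic and allylic methylene of the C8 prenyl group instead of C4, or abstraction at C4 may be slow if the C4–H bond lies in the plane of ring A.
Fallback, setting out from 20 and returning at 22: solvolysis of the labile benzylic methyl ether with PPTS in THF/H2O at rt should give the flavan-4-ol F5 as a mixture of C4 epimers, and Dess–Martin periodinane with NaHCO3 in CH2Cl2 should oxidise it to 22.

Step 8. O-alkylation and double alkylation may compete with ortho C-prenylation.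
Fallback, setting out from 10 and returning at 12: allyl bromide with K2CO3 in acetone should give the allyl ether F6. Claisen rearrangement in N,N-diethylaniline at 180 °C (para blocked, both ortho positions equivalent) should give the ortho-allylphenol F7. Cross-metathesis with 2-methyl-2-butene and the second-generation Grubbs catalyst RuCl2(=CHPh)(PCy3)(H2IMes) in CH2Cl2 at 40 °C should turn the allyl into the prenyl group of 12; the hindered 1,1-disubstituted alkene of the side chain is expected to stay inert.

**Further compounds**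

F1 | step 11 | 1-aryl-ethanol from MeMgBr addition to 14 (both carbinol epimers) | C=C(C)[C@H](O[Si](C)(C)C(C)(C)C)Cc1c(OCOC)c(CC=C(C)C)c(O)c(C(C)O)c1OCOC
F2 | step 11 | 2-hydroxyacetophenone corresponding to 14 | C=C(C)[C@H](O[Si](C)(C)C(C)(C)C)Cc1c(OCOC)c(CC=C(C)C)c(O)c(C(C)=O)c1OCOC
F3 | step 11 | (E)-dimethylamino enaminone of F2 | C=C(C)[C@H](O[Si](C)(C)C(C)(C)C)Cc1c(OCOC)c(CC=C(C)C)c(O)c(C(=O)/C=C/N(C)C)c1OCOC
F4 | step 11 | 5,7-bis(methoxymethoxy)-8-prenyl-6-[(2R)-2-(tert-butyldimethylsilyloxy)-3-methylbut-3-enyl]chromone | C=C(C)[C@H](O[Si](C)(C)C(C)(C)C)Cc1c(OCOC)c(CC=C(C)C)c2occc(=O)c2c1OCOC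
F5 | step 13 | flavan-4-ol from 20 (both C4 epimers) | C=C(C)[C@H](O[Si](C)(C)C(C)(C)C)Cc1c(OCOC)c(CC=C(C)C)c2c(c1OCOC)C(O)C[C@@H](c1ccc(OC(C)=O)cc1)O2
F6 | step 8 | allyl ether of phenol 10 | C=C(C)[C@H](O[Si](C)(C)C(C)(C)C)Cc1c(OCOC)cc(OCC=C)cc1OCOC
F7 | step 8 | 2-allyl derivative of phenol 10 | C=C(C)[C@H](O[Si](C)(C)C(C)(C)C)Cc1c(OCOC)c(CC=C)c(O)cc1OCOC
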